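**Balance first.** Z, L and G together kept the charge: the west run's last reading summed to 100%. So I followed the Z left, and took this flask's G as the charge less its Z and L.

in all of them: Z 0.25 M
- west: D 0.625 M; the very flask that is asked about, followed so far
- south: D 1.2 M; run made earlier
- flask: D 0.625 M; time 15 d

- west (time / h: Z / %, L / %, G / %): 2.50: 94.3, 2.8, 3.3; 8.00: 82.2, 7.9, 8.7; 12.0: 70.6, 10.6, 18.4; 20.0: 51.3, 11.3, 35.5; 30.0: 26.9, 13.5, 59.6
- south (time / d: Z / %, L / %, G / %): 0.500: 70.6, 17.2, 14.3; 1.67: 1.8, 23.6, 74.5; 3.00: 0, 23.0, 76.2; 4.00: 0, 23.3, 76.6; 6.00: 0.5, 22.9, 77.4

(readings scatter by 1 percentage point)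

- in percentages every species weighs as the Z in it: one G counts as two
- at the start none of Z is in solution
- a reading or a percentage of L counts all its forms, free or not
- what has only dissolved of Z counts as not reacted
- the reaction counts as stopped when no species that holds the Z changes by six tenths of a point or more over the second half of the time

* at 15 d, what has stopped the reaction, if anything has (for what has run out or reacted, a solid counts together with what of it has only dissolved) (D has run out first / forward and back rates have come level / it is still moving / all of Z has reacted)
* part of the Z that has turned into other species by 15 d (what has only dissolved does not count)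
* amount of L at 15 d, in percent of the Z charged
* amount of G at 15 d, in percent of the Z charged

**Turned round.** What would have to be true for this flask still to hold Z at 15 d? West lost Z at 0.0245 h⁻¹ of the charge, and south, with twice the D, lost it at 0.0245 h⁻¹. At that pace I reckoned the flask's Z at zero by 1.71 d, so the loss would have to run 8.77 times slower from the start. For D to be the limiting reagent, each Z would have to take 2.50 D; I allowed one at most, which by my reckoning left 60.0% of the D.

**Plateau ratio.** South's L read flat from 3.00 d, when its Z read 0%, at a mean of 23.1%. That reading gave 0.0481, the plateau ratio, final [L] over starting [D]. I assumed the same ratio at this flask's D, with the same Z charged, which gave [L] = 0.0300 M, so I expected L 12.0% and G 88.0%. West's L read 11.3% and 13.5% at its last two times, near that level.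

**The result.** The forecast said all of Z has reacted, with 100% converted, L 12% and G 88%, noting that "South stays flat once Z is gone". The flask gave: all of Z has reacted, with 100% converted, L 12.3%, G 87.7% and D 78% of its charge left; my plateau ratio of 0.0481 had given L 12.0%.

    Z ⇌ X, rate k1*(cs1 - [X]) while solid is left; crystals form when [X] > cs1 (solubility = 0.140 M, k = 0.0439 h⁻¹)
    X + D → L (k = 8.67 L mol⁻¹ h⁻¹)
    X + L → G (k = 143 L mol⁻¹ h⁻¹)
    J ⇌ L, rate k4*(cs4 - [L]) while solid is left; crystals form when [L] > cs4 (solubility = 0.0800 M, k = 7.69 h⁻¹)

**Near level.** At 0.852 d, dissolved L in this flask was made 1.08 times as fast as it was used, each step taken net and going into its other forms counted as use; half of the dissolving of Z was done by 0.852 d. By 7.50 d the flask stood at L 12.3% and G 87.7%, and at 150 d it still held L 12.3% and G 87.7%.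

**Second flask.** With 0.15 M of Z and the same D, the plateau ratio gave L 20.0% and G 80.0%. The computed flask gave L 21.0% and G 79.0%.

(All runs are simulated for an exercise, noise included.)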